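The chemist who must stop the teal flask, so far followed to 10.0 h, needs to know how quickly target goes once it has peaked.

common to all: substrate 10 mM

| flask | partner | capture agent | remark | time |
|---|---|---|---|---|
| teal | 1.8 equiv | 0.20 mM | the very flask that is asked about, followed so far |  |
| red | 1.8 equiv | 0.13 mM | run made earlier |  |
| flask | 1.80 equiv | 0.200 mM |  | 25 h |

- teal (time / h: target / %, substrate / %): 1.33: 31.2, 1.4; 2.00: 47.8, 0.5; 3.00: 61.0, 0.4; 5.00: 67.2, 1.1; 6.00: 66.9, 1.8; 10.0: 62.8, 0
- red (time / h: target / %, substrate / %): 1.33: 31.0, 1.4; 2.00: 48.7, 1.1; 3.00: 59.2, 0; 5.00: 67.5, 0; 6.00: 68.8, 0; 10.0: 62.8, 0.6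

(each reading ± 1 percentage point)

* the best time, 25 h at the latest, for target
* the amount of target, in percent of the substrate charged, at that time
* the first time at which target reaches 47%, in the same percent

- the analysis behind the earlier runs scatters by 1 percentage point, standard deviation

1. Teal and red differ in capture agent, yet their target readings stand 1.9 percentage points apart at 6.00 h and are both 62.8% at 10.0 h. Against a scatter of 1 point, that allows pooling them as one curve.

2. Logarithms suit a slow loss. Let D, the decade time, be the time in which target would fall tenfold at its pace after the peak. The pooled fall from 6.00 h to 10.0 h gives D = 119 h.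

3. Objection: that rests on a small drop. Teal alone gives 146 h and red alone 101 h, so D is a range, and the pooled value lies inside it.

4. The pooled readings at 5.00 h and 6.00 h match within the scatter, so the best time is put between them, at 5.50 h, with about 67.8% read there. Objection: the later reading may already be past the peak. At pace D this costs 0.66 points, which is within the scatter.

5. Objection: target might recover later. No reading rises after 6.00 h, so the peak stands, and D carries it down 0.164 of a decade to 46.6% at 25 h.

6. The chord below 2.00 h puts 47% at 1.95 h. Objection: the curve bends, and the chord above gives 1.89 h, so the time lies between the two.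

The forecast gave 5.5 h, 68% and 1.95 h, adding “Nothing suggests a later recovery before 25 h”.

The flask gives 5.45 h, 67.5% and 1.94 h.

    second intermediate + capture agent → trapped intermediate (k = 51.1 M⁻¹ h⁻¹)
    open intermediate + second intermediate ⇌ target (K = 410 M⁻¹, k = 64.0 M⁻¹ h⁻¹)
    partner → second intermediate (k = 0.910 h⁻¹)
    2 second intermediate → homo product (k = 12.6 M⁻¹ h⁻¹)
    substrate → open intermediate (k = 3.22 h⁻¹)
    substrate → decomposition product (k = 5.81 × 10⁻⁴ h⁻¹)

The flask holds 48.9% of target at 25.0 h, where D gave 46.6%. Its simulated fall from the peak corresponds to a decade time of 140 h, within the range of teal and red. Open intermediate in the flask grows from 32.5% at 5.45 h to 51.0% at 25.0 h. The neighbour charged with 0.720 equiv of partner peaks at 41.9%, and D, applied over as many hours as separate 5.45 h from 25 h, takes that to 28.7%. Simulated, the neighbour holds 36.1% at 25.0 h.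

(The numbers in the tables stem from a simulated flask with made-up constants.)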